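Everything rests on cutting the upper pyran ring (ring C) at O1–C2 and C3–C4. The feature used is C4 itself: it links ring A of the upper unit to C8' of the lower flavan and lies ortho to O1, so ionisation at C4 turns O1–C8a–C4a–C4 into an o-quinone methide that is already arylated by the lower unit. One acid-catalysed [4+2] addition of a (Z)-styrylsilane then closes ring C, forms both bonds and sets C2, C3 and C4, silicon serving as a masked 3-OH. The precursor is a perbenzylated diaryl carbinol with a free ortho phenol, bromine-capped at C6, C8 and C6' so that no arene C–H can trap the methide.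

Key step: step 13

Remarks on the chemistry:
- Flavan numbering is used; primes mark the lower unit joined through C8'.
- The bromine atoms at C6, C8 and C6' are spectators. Without them the free positions of the phloroglucinol rings would be better nucleophiles than the vinylsilane and the methide would self-condense by Friedel–Crafts alkylation. They leave with the benzyl ethers in step 15.
- Bromine raises the CIP rank of C4a above C8', so compounds 20–22 are labelled 4S although their geometry is that of the 4R target.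
- Assumption: both enantiomers of the acid in step 13 are at hand and the one matched to the (2R,3R) lower unit is found by trial; a wrong-face adduct would be a diastereomer and separable.

Step 1
Reactants: 1 rac-1-phenylprop-2-en-1-ol
Product: 2 (S)-[(R)-oxiran-2-yl](phenyl)methanol
Conditions: Ti(OiPr)4 (0.1 equiv), L-(+)-diisopropyl tartrate (0.12 equiv), t-BuOOH (0.45 equiv), 4 Å MS, CH2Cl2, −20 °C
Reagents that add atoms: tert-butyl hydroperoxide, CC(C)(C)OO
Why: Sharpless kinetic resolution, in which the L-tartrate catalyst should epoxidise the (R)-enantiomer of 1 much faster than the (S)-enantiomer and on the face that gives the anti (erythro) epoxy alcohol, so that stopping below half conversion sets both centres of 2.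

Step 2
Reactants: 2 (S)-[(R)-oxiran-2-yl](phenyl)methanol; 3 3,5-bis(benzyloxy)phenol
Product: 4 (R)-2-[(R)-[3,5-bis(benzyloxy)phenoxy](phenyl)methyl]oxirane
Conditions: PPh3, DIAD, toluene, 0 °C → rt
Reagents that add atoms: none
Why: Mitsunobu etherification, in which the phenol displaces the activated benzylic hydroxyl by SN2 with inversion, so the (S)-carbinol becomes the (R)-aryl ether carbon (future C2') while the epoxide carbon (future C3') is untouched.

Step 3
Reactants: 4 (R)-2-[(R)-[3,5-bis(benzyloxy)phenoxy](phenyl)methyl]oxirane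
Product: 5 (2R,3R)-5,7-bis(benzyloxy)-2-phenylchroman-3-ol
Conditions: AuCl3 (5 mol %), AgOTf (15 mol %), ClCH2CH2Cl, 50 °C
Reagents that add atoms: none
Why: Intramolecular Friedel–Crafts epoxy–arene cyclisation, a known gold-catalysed route from aryl glycidyl ethers to flavan-3-ols, in which the ring carbon ortho to the ether oxygen opens the epoxide at its terminal carbon (6-endo) without touching C2 or C3, so the 2,3-cis (2R,3R) relation is carried over.

Step 4
Reactants: 5 (2R,3R)-5,7-bis(benzyloxy)-2-phenylchroman-3-ol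
Product: 6 (2R,3R)-3,5,7-tris(benzyloxy)-2-phenylchroman
Conditions: NaH, BnBr, n-Bu4NI (cat.), DMF, 0 °C → rt
Reagents that add atoms: benzyl bromide, BrCc1ccccc1
Why: Williamson etherification of the secondary alcohol, which protects O3' against the organolithium of step 10 with a group that leaves in the final hydrogenolysis.

Step 5
Reactants: 6 (2R,3R)-3,5,7-tris(benzyloxy)-2-phenylchroman
Product: 7 (2R,3R)-3,5,7-tris(benzyloxy)-8-iodo-2-phenylchroman
Conditions: NIS (1.0 equiv), DMF, 0 °C → rt
Reagents that add atoms: N-iodosuccinimide, O=C1CCC(=O)N1I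
Why: Electrophilic aromatic iodination, expected at C8 as in the known C8-selective halogenation of 5,7-dibenzyloxyflavans, because C8 (next to the ring oxygen) is less hindered than C6 (between two benzyloxy groups).

Step 6
Reactants: 7 (2R,3R)-3,5,7-tris(benzyloxy)-8-iodo-2-phenylchroman
Product: 8 (2R,3R)-3,5,7-tris(benzyloxy)-6-bromo-8-iodo-2-phenylchroman
Conditions: NBS (1.05 equiv), CH2Cl2, 0 °C
Reagents that add atoms: N-bromosuccinimide, O=C1CCC(=O)N1Br
Why: Electrophilic aromatic bromination at the only remaining activated C–H of ring A, which installs the C6' cap and leaves iodine as the faster-exchanging halogen for step 10.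

Step 7
Reactants: 3 3,5-bis(benzyloxy)phenol
Product: 9 4,6-bis(benzyloxy)-2-hydroxybenzaldehyde
Conditions: MgCl2, Et3N, (CH2O)n, MeCN, reflux
Reagents that add atoms: paraformaldehyde (formaldehyde source), C=O
Why: Casnati–Skattebøl ortho-formylation, in which the magnesium phenoxide delivers formaldehyde only to the position ortho to OH and a second formaldehyde oxidises the benzylic alkoxide to the aldehyde.

Step 8
Reactants: 9 4,6-bis(benzyloxy)-2-hydroxybenzaldehyde
Product: 10 4,6-bis(benzyloxy)-3,5-dibromo-2-hydroxybenzaldehyde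
Conditions: NBS (2.1 equiv), MeCN, 0 °C → rt
Reagents that add atoms: N-bromosuccinimide, O=C1CCC(=O)N1Br
Why: Electrophilic aromatic bromination of the two remaining ring positions (ortho and para to the phenol), which become the C8 and C6 caps of the upper unit.

Step 9
Reactants: 10 4,6-bis(benzyloxy)-3,5-dibromo-2-hydroxybenzaldehyde
Product: 11 4,6-bis(benzyloxy)-3,5-dibromo-2-[(tert-butyldimethylsilyl)oxy]benzaldehyde
Conditions: TBSCl, imidazole, DMF, rt
Reagents that add atoms: tert-butyldimethylsilyl chloride, CC(C)(C)[Si](C)(C)Cl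
Why: Silylation of the acidic phenol, so that the aldehyde is not turned into an unreactive phenoxide and no aryllithium is lost to an O–H in step 10.

Step 10
Reactants: 8 (2R,3R)-3,5,7-tris(benzyloxy)-6-bromo-8-iodo-2-phenylchroman; 11 4,6-bis(benzyloxy)-3,5-dibromo-2-[(tert-butyldimethylsilyl)oxy]benzaldehyde
Product: 14 [4,6-bis(benzyloxy)-3,5-dibromo-2-hydroxyphenyl][(2R,3R)-3,5,7-tris(benzyloxy)-6-bromo-2-phenylchroman-8-yl]methanol (both carbinol epimers), via aryllithium 12 (not isolated), via silylated lithium alkoxide 13 (not isolated)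
Conditions: n-BuLi (1.05 equiv), THF, −78 °C; 11, −78 °C; AcOH, −78 °C; n-Bu4NF, THF, 0 °C
Reagents that add atoms: none
Why: Iodine–lithium exchange is far faster than bromine–lithium exchange at −78 °C, so the aryllithium forms at C8' only and adds to the aldehyde (1,2-addition), the cold acetic acid quench stops silyl migration and loss of silanolate, and buffered fluoride then frees the phenol from whichever oxygen carries silicon, the carbinol centre being left unset because step 13 planarises it.

Step 11
Reactants: 15 phenylacetylene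
Product: 16 benzyldimethyl(phenylethynyl)silane
Conditions: n-BuLi, THF, −78 °C; BnMe2SiCl, −78 °C → rt
Reagents that add atoms: benzylchlorodimethylsilane, C[Si](C)(Cl)Cc1ccccc1
Why: Deprotonation of the terminal alkyne and silylation of the lithium acetylide at silicon, a standard route to alkynylsilanes.

Step 12
Reactants: 16 benzyldimethyl(phenylethynyl)silane
Product: 18 (Z)-benzyldimethyl(styryl)silane, via alkenylalane 17 (not isolated)
Conditions: i-Bu2AlH, N-methylpyrrolidine, heptane, 60 °C; aq NH4Cl, 0 °C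
Reagents that add atoms: none
Why: Hydroalumination of the silylalkyne in the presence of a donor amine adds H and Al cis (aluminium on the silicon-bearing carbon) and suppresses isomerisation, and protonolysis with retention then gives the Z-vinylsilane.

Step 13
Reactants: 14 [4,6-bis(benzyloxy)-3,5-dibromo-2-hydroxyphenyl][(2R,3R)-3,5,7-tris(benzyloxy)-6-bromo-2-phenylchroman-8-yl]methanol (both carbinol epimers); 18 (Z)-benzyldimethyl(styryl)silane
Product: 20 (2R,3R)-3,5,7-tris(benzyloxy)-6-bromo-8-[(2R,3R,4S)-5,7-bis(benzyloxy)-3-[benzyl(dimethyl)silyl]-6,8-dibromo-2-phenylchroman-4-yl]-2-phenylchroman (upper unit 2,3-cis-3,4-trans), via o-quinone methide 19 (not isolated)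
Conditions: (R)- or (S)-3,3'-bis(2,4,6-triisopropylphenyl)-1,1'-binaphthalene-2,2'-diyl N-(trifluoromethylsulfonyl)phosphoramide (10 mol %), 18 (5 equiv), 5 Å MS, CHCl3, −30 → 0 °C
Reagents that add atoms: none
Why: Proposed new method: the acid dehydrates 14 (both carbinol epimers give the same planar species) to the hydrogen-bonded o-quinone methide 19, whose C4 is attacked by the silicon-bearing carbon of 18 so that charge builds at C2, benzylic and β to silicon, and O1 then closes on C2 in an asynchronous, suprafacial inverse-demand hetero-Diels–Alder reaction. The closest known reaction type is the Brønsted acid-catalysed [4+2] cycloaddition of o-quinone methides (from o-hydroxybenzyl alcohols) with styrenes to 2,4-diarylchromans, which has not been shown with a β-silyl styrene or with a methide carbon flanked by four ortho substituents. Ring C of the upper unit closes in cycloaddition mode, C3–C4 leading and O1–C2 completing the six-membered ring before silicon can be lost from the β-silyl cation. The C2/C3 cis relation follows from the Z geometry of 18 through syn addition, the C3/C4 trans relation from the exo approach in which SiMe2Bn and phenyl point away from the methide ring and its C5 benzyloxy group, and the absolute sense from the chiral phosphoramide anion held at O1. The step therefore needs regio-, exo- and facial selectivity: β-silicon plus phenyl secure the regiochemistry, the size of the silyl group the exo mode, the catalyst the face (the resident lower-unit centres make any wrong-face adduct a separable diastereomer), and the bromine caps ensure that the only π-nucleophile available to 19 is the alkene.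

Step 14
Reactants: 20 (2R,3R)-3,5,7-tris(benzyloxy)-6-bromo-8-[(2R,3R,4S)-5,7-bis(benzyloxy)-3-[benzyl(dimethyl)silyl]-6,8-dibromo-2-phenylchroman-4-yl]-2-phenylchroman
Product: 22 (2R,3R,4S)-5,7-bis(benzyloxy)-6,8-dibromo-2-phenyl-4-[(2R,3R)-3,5,7-tris(benzyloxy)-6-bromo-2-phenylchroman-8-yl]chroman-3-ol, via fluorosilane 21 (not isolated)
Conditions: n-Bu4NF, THF, 0 °C → rt; KHCO3, 30% H2O2, MeOH/THF, rt → 40 °C
Reagents that add atoms: hydrogen peroxide, OO
Why: Tamao–Fleming oxidation, in which fluoride removes the benzyl group from silicon and hydroperoxide then triggers 1,2-migration of C3 from silicon to oxygen with retention, so the axial silyl group becomes the axial 3-OH, β-elimination being disfavoured because, with the C2 phenyl equatorial, the C3–Si bond is not antiperiplanar to C2–O1.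

Step 15
Reactants: 22 (2R,3R,4S)-5,7-bis(benzyloxy)-6,8-dibromo-2-phenyl-4-[(2R,3R)-3,5,7-tris(benzyloxy)-6-bromo-2-phenylchroman-8-yl]chroman-3-ol
Product: 23 (2R,3R,4R)-2-phenyl-4-[(2R,3R)-3,5,7-trihydroxy-2-phenylchroman-8-yl]chroman-3,5,7-triol
Conditions: H2 (1 atm), Pd(OH)2/C, NaOAc, THF/MeOH/H2O, rt
Reagents that add atoms: none
Why: Catalytic hydrogenolysis cleaves the five benzyl ethers and the three aryl C–Br bonds in one operation, as is known for bromine-capped benzylated flavan oligomers, while acetate buffers the HBr that would otherwise threaten the acid-labile C4–C8' bond; no stereocentre is touched.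

Compound list
1 | rac-1-phenylprop-2-en-1-ol | C=CC(O)c1ccccc1 | starting material
2 | (S)-[(R)-oxiran-2-yl](phenyl)methanol (anti epoxy alcohol) | O[C@@H](c1ccccc1)[C@H]1CO1 | intermediate
3 | 3,5-bis(benzyloxy)phenol | Oc1cc(OCc2ccccc2)cc(OCc2ccccc2)c1 | starting material
4 | (R)-2-[(R)-[3,5-bis(benzyloxy)phenoxy](phenyl)methyl]oxirane | c1ccccc1COc1cc(OCc2ccccc2)cc(O[C@H](c2ccccc2)[C@H]2CO2)c1 | intermediate
5 | (2R,3R)-5,7-bis(benzyloxy)-2-phenylchroman-3-ol (2,3-cis) | c1ccccc1COc1cc(OCc2ccccc2)c2c(c1)O[C@H](c1ccccc1)[C@H](O)C2 | intermediate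
6 | (2R,3R)-3,5,7-tris(benzyloxy)-2-phenylchroman | c1ccccc1COc1cc(OCc2ccccc2)c2c(c1)O[C@H](c1ccccc1)[C@H](OCc1ccccc1)C2 | intermediate
7 | (2R,3R)-3,5,7-tris(benzyloxy)-8-iodo-2-phenylchroman | c1ccccc1COc1cc(OCc2ccccc2)c2c(c1I)O[C@H](c1ccccc1)[C@H](OCc1ccccc1)C2 | intermediate
8 | (2R,3R)-3,5,7-tris(benzyloxy)-6-bromo-8-iodo-2-phenylchroman | c1ccccc1COc1c(Br)c(OCc2ccccc2)c2c(c1I)O[C@H](c1ccccc1)[C@H](OCc1ccccc1)C2 | intermediate
9 | 4,6-bis(benzyloxy)-2-hydroxybenzaldehyde | O=Cc1c(O)cc(OCc2ccccc2)cc1OCc1ccccc1 | intermediate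
10 | 4,6-bis(benzyloxy)-3,5-dibromo-2-hydroxybenzaldehyde | O=Cc1c(O)c(Br)c(OCc2ccccc2)c(Br)c1OCc1ccccc1 | intermediate
11 | 4,6-bis(benzyloxy)-3,5-dibromo-2-[(tert-butyldimethylsilyl)oxy]benzaldehyde | O=Cc1c(O[Si](C)(C)C(C)(C)C)c(Br)c(OCc2ccccc2)c(Br)c1OCc1ccccc1 | intermediate
12 | [(2R,3R)-3,5,7-tris(benzyloxy)-6-bromo-2-phenylchroman-8-yl]lithium | [Li]c1c(OCc2ccccc2)c(Br)c(OCc2ccccc2)c2c1O[C@H](c1ccccc1)[C@H](OCc1ccccc1)C2 | intermediate
13 | lithium alkoxide of the O-silylated benzhydrol from 12 and 11 (both carbinol epimers) | [Li+].[O-]C(c1c(O[Si](C)(C)C(C)(C)C)c(Br)c(OCc2ccccc2)c(Br)c1OCc1ccccc1)c1c(OCc2ccccc2)c(Br)c(OCc2ccccc2)c2c1O[C@H](c1ccccc1)[C@H](OCc1ccccc1)C2 | intermediate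
14 | [4,6-bis(benzyloxy)-3,5-dibromo-2-hydroxyphenyl][(2R,3R)-3,5,7-tris(benzyloxy)-6-bromo-2-phenylchroman-8-yl]methanol (both carbinol epimers) | OC(c1c(O)c(Br)c(OCc2ccccc2)c(Br)c1OCc1ccccc1)c1c(OCc2ccccc2)c(Br)c(OCc2ccccc2)c2c1O[C@H](c1ccccc1)[C@H](OCc1ccccc1)C2 | intermediate
15 | phenylacetylene | C#Cc1ccccc1 | starting material
16 | benzyldimethyl(phenylethynyl)silane | C[Si](C)(Cc1ccccc1)C#Cc1ccccc1 | intermediate
17 | [(Z)-1-[benzyl(dimethyl)silyl]-2-phenylethenyl]bis(2-methylpropyl)alane (Si and Ph cis) | CC(C)C[Al](CC(C)C)/C(=C/c1ccccc1)[Si](C)(C)Cc1ccccc1 | intermediate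
18 | (Z)-benzyldimethyl(styryl)silane | C[Si](C)(Cc1ccccc1)/C=C\c1ccccc1 | intermediate
19 | 3,5-bis(benzyloxy)-2,4-dibromo-6-[[(2R,3R)-3,5,7-tris(benzyloxy)-6-bromo-2-phenylchroman-8-yl]methylidene]cyclohexa-2,4-dien-1-one (o-quinone methide, alkene geometry not fixed) | O=C1C(Br)=C(OCc2ccccc2)C(Br)=C(OCc2ccccc2)C1=Cc1c(OCc2ccccc2)c(Br)c(OCc2ccccc2)c2c1O[C@H](c1ccccc1)[C@H](OCc1ccccc1)C2 | intermediate
20 | (2R,3R)-3,5,7-tris(benzyloxy)-6-bromo-8-[(2R,3R,4S)-5,7-bis(benzyloxy)-3-[benzyl(dimethyl)silyl]-6,8-dibromo-2-phenylchroman-4-yl]-2-phenylchroman | c1ccccc1COc1c(Br)c(OCc3ccccc3)c2c(c1Br)O[C@H](c1ccccc1)[C@H]([Si](C)(C)Cc1ccccc1)[C@H]2c1c(OCc3ccccc3)c(Br)c(OCc3ccccc3)c2c1O[C@H](c1ccccc1)[C@H](OCc1ccccc1)C2 | intermediate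
21 | 3-(fluorodimethylsilyl) analogue of 20, same configuration | c1ccccc1COc1c(Br)c(OCc3ccccc3)c2c(c1Br)O[C@H](c1ccccc1)[C@H]([Si](C)(C)F)[C@H]2c1c(OCc3ccccc3)c(Br)c(OCc3ccccc3)c2c1O[C@H](c1ccccc1)[C@H](OCc1ccccc1)C2 | intermediate
22 | (2R,3R,4S)-5,7-bis(benzyloxy)-6,8-dibromo-2-phenyl-4-[(2R,3R)-3,5,7-tris(benzyloxy)-6-bromo-2-phenylchroman-8-yl]chroman-3-ol | c1ccccc1COc1c(Br)c(OCc3ccccc3)c2c(c1Br)O[C@H](c1ccccc1)[C@H](O)[C@H]2c1c(OCc3ccccc3)c(Br)c(OCc3ccccc3)c2c1O[C@H](c1ccccc1)[C@H](OCc1ccccc1)C2 | intermediate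
23 | (2R,3R,4R)-2-phenyl-4-[(2R,3R)-3,5,7-trihydroxy-2-phenylchroman-8-yl]chroman-3,5,7-triol (CNP0154953.1) | Oc1cc(O)c2c(c1)O[C@H](c1ccccc1)[C@H](O)[C@H]2c1c(O)cc(O)c2c1O[C@H](c1ccccc1)[C@H](O)C2 | target

Total step count: 15. Longest linear sequence: 10 steps (steps 1–6, 10, 13, 14, 15).

Steps most likely to fail

Step 13. Several processes can defeat it:
- bond formation at the crowded methide carbon may be too slow;
- the β-silyl cation may lose silicon before O1 closes, giving vinylation instead of annulation;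
- exo or facial selectivity may be poor;
- the acid may cleave the C4–C8' bond.

The fallback is the known cationic interflavan coupling and uses no silicon. It sets out from 5 and 6. Benzylic oxidation of 5 at C4 (DDQ, 2-ethoxyethanol, CH2Cl2, rt) should give (2R,3R,4S)-5,7-bis(benzyloxy)-4-(2-ethoxyethoxy)-2-phenylchroman-3-ol F1. Activation of F1 with TMSOTf (CH2Cl2, −78 °C) in the presence of excess 6 should give the 4→8' dimer (2R,3R,4R)-5,7-bis(benzyloxy)-2-phenyl-4-[(2R,3R)-3,5,7-tris(benzyloxy)-2-phenylchroman-8-yl]chroman-3-ol F2. The nucleophile enters anti to the 3-OH, which is the established 3,4-trans outcome in the 2,3-cis series, and the excess of 6 suppresses self-condensation. Hydrogenolysis of F2 (H2, Pd(OH)2/C, THF/MeOH/H2O) returns to the route at 23.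

Step 14. Fluoride attack on the hindered silicon may be slow, or the basic medium may cause protodesilylation or ring opening by loss of O1. The fallback changes the unmasking from nucleophilic to electrophilic (Fleming oxidation of a phenylsilane) and sets out from 15 and 14. Phenylacetylene is silylated with n-BuLi and PhMe2SiCl to dimethyl(phenyl)(phenylethynyl)silane F3. Hydroalumination and protonolysis as in step 12 give (Z)-dimethyl(phenyl)(styryl)silane F4. The cycloaddition with 14 under the conditions of step 13, by then reduced to practice, gives the 3-[dimethyl(phenyl)silyl] analogue of 20 F5. F5 is oxidised with Hg(OAc)2 and AcOOH in AcOH at rt: ipso-mercuration removes the phenyl group at the periphery of silicon and peracid then effects the C-to-O shift with retention. The fully substituted, bromine-capped A rings offer no site for mercuration. The sequence returns to the route at 22.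

Step 10. The addition joins two di-ortho-substituted partners and may be slow enough for lithium–bromine scrambling, or for silyl migration with loss of silanolate (premature methide formation under basic conditions), to compete. The fallback drops the protecting group and the lithium reagent and sets out from 8 and 10. Iodine–magnesium exchange on 8 with i-PrMgCl·LiCl (THF, −20 °C), which leaves aryl bromides alone, gives chloro[(2R,3R)-3,5,7-tris(benzyloxy)-6-bromo-2-phenylchroman-8-yl]magnesium F6. Aldehyde 10 is deprotonated with one equivalent of t-BuMgCl to chloromagnesium 3,5-bis(benzyloxy)-2,4-dibromo-6-formylphenolate F7, a chelated phenoxide that cannot shed a leaving group. The two are combined (THF, −20 °C → rt), the classical aryl Grignard route to o-hydroxybenzhydrols, and quenched with aq NH4Cl to return to the route at 14.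

Further compounds
F1 | step 13 | (2R,3R,4S)-5,7-bis(benzyloxy)-4-(2-ethoxyethoxy)-2-phenylchroman-3-ol | c1ccccc1COc1cc(OCc2ccccc2)c2c(c1)O[C@H](c1ccccc1)[C@H](O)[C@H]2OCCOCC
F2 | step 13 | (2R,3R,4R)-5,7-bis(benzyloxy)-2-phenyl-4-[(2R,3R)-3,5,7-tris(benzyloxy)-2-phenylchroman-8-yl]chroman-3-ol | c1ccccc1COc1cc(OCc3ccccc3)c2c(c1)O[C@H](c1ccccc1)[C@H](O)[C@H]2c1c(OCc3ccccc3)cc(OCc3ccccc3)c2c1O[C@H](c1ccccc1)[C@H](OCc1ccccc1)C2
F3 | step 14 | dimethyl(phenyl)(phenylethynyl)silane | C[Si](C)(c1ccccc1)C#Cc1ccccc1
F4 | step 14 | (Z)-dimethyl(phenyl)(styryl)silane | C[Si](C)(c1ccccc1)/C=C\c1ccccc1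
F5 | step 14 | (2R,3R)-3,5,7-tris(benzyloxy)-6-bromo-8-[(2R,3R,4S)-5,7-bis(benzyloxy)-6,8-dibromo-3-[dimethyl(phenyl)silyl]-2-phenylchroman-4-yl]-2-phenylchroman | c1ccccc1COc1c(Br)c(OCc3ccccc3)c2c(c1Br)O[C@H](c1ccccc1)[C@H]([Si](C)(C)c1ccccc1)[C@H]2c1c(OCc3ccccc3)c(Br)c(OCc3ccccc3)c2c1O[C@H](c1ccccc1)[C@H](OCc1ccccc1)C2
F6 | step 10 | chloro[(2R,3R)-3,5,7-tris(benzyloxy)-6-bromo-2-phenylchroman-8-yl]magnesium | Cl[Mg]c1c(OCc2ccccc2)c(Br)c(OCc2ccccc2)c2c1O[C@H](c1ccccc1)[C@H](OCc1ccccc1)C2
F7 | step 10 | chloromagnesium 3,5-bis(benzyloxy)-2,4-dibromo-6-formylphenolate | O=Cc1c(O[Mg]Cl)c(Br)c(OCc2ccccc2)c(Br)c1OCc1ccccc1
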